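**Plan**

- Retrosynthesis: the side chain is cut at the enone C(=O)–C(alkene) bond (alkynyl anion plus aldehyde) and at C2'–C3' (neopentyl organocerium plus chromenylacetaldehyde). The chromene is then cut at O1–C8a and at C4–C4a (alkyne–aryl coupling).
- Forward: (R)-citramalic acid gives a silylated tertiary propargylic alcohol. Sonogashira coupling with 2-bromo-1-iodo-5-methoxy-3-methylbenzene, Lindlar reduction and Pd-catalysed O1–C8a closure then build the pyran ring, the only ring made in the route. The cyclopentane is one ring of cis-1,5-dimethylbicyclo[3.3.0]octane-3,7-dione, whose other ring is cut open.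
- Enabling feature: in the 2H-chromene, O1 sits on the fully substituted C2 and is tied through the cis C3=C4 bond to C4a, the neighbour of C8a. A (Z)-alkenyl tertiary alcohol with Br at C8a therefore has alkoxide and aryl halide in place. C2 with O1, CH3, C3 and the C1'H2–C2' arm corresponds to C2 of (R)-citramalic acid with OH, CH3, CO2H and CH2CO2H.
- Stereochemistry: C2 (R) comes from citramalic acid and is never touched. The two quaternary cyclopentane carbons are cis through the bicyclooctane ring fusion, and their absolute sense comes from enantiotopos-selective deprotonation by a chiral lithium amide. The Z enone comes from a Lindlar reduction; the carbinol centres of the coupling steps are oxidised away at the end.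

Key step: step 9

Remark: cis-1,5-dimethylbicyclo[3.3.0]octane-3,7-dione (17) is taken as a purchasable compound.
Remark: the (R,R)-amide in step 14 is assumed to remove a proton from the α-methylene that leads to 22; if it prefers the other one, the (S,S)-amide is used and nothing else changes.
Remark: the carbinol and lactol centres formed in steps 18 and 19 are not controlled and are cleared in step 21, so 29, 30, 33 and 34 are carried as epimer mixtures.

**Step 1**
Reactants: 1 (R)-citramalic acid
Product: 2 (R)-2-(2,2,4-trimethyl-5-oxo-1,3-dioxolan-4-yl)acetic acid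
Conditions: 2,2-dimethoxypropane (solvent), TsOH (cat.), 25 °C
Reagents that add atoms: 2,2-dimethoxypropane, COC(C)(C)OC
Why: Acid-catalysed transacetalisation should tie the α-hydroxy acid unit into the five-membered dioxolanone in preference to the six-membered alternative from the β-carboxyl, leaving CH2CO2H free and the quaternary stereocentre untouched.

**Step 2**
Reactants: 2 (R)-2-(2,2,4-trimethyl-5-oxo-1,3-dioxolan-4-yl)acetic acid
Product: 3 (R)-5-(2-hydroxyethyl)-2,2,5-trimethyl-1,3-dioxolan-4-one
Conditions: BH3·SMe2, THF, 0 → 25 °C; H2O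
Reagents that add atoms: none
Why: Borane reduction of a free carboxylic acid (through the acyloxyborane) is much faster than attack on the ester-type dioxolanone carbonyl, and the crude alcohol is silylated at once so that translactonisation has no time to occur.

**Step 3**
Reactants: 3 (R)-5-(2-hydroxyethyl)-2,2,5-trimethyl-1,3-dioxolan-4-one
Product: 4 (R)-5-[2-(tert-butyldimethylsilyloxy)ethyl]-2,2,5-trimethyl-1,3-dioxolan-4-one
Conditions: TBSCl, imidazole, DMF, 0 → 25 °C
Reagents that add atoms: tert-butyldimethylsilyl chloride, CC(C)(C)[Si](C)(C)Cl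
Why: Imidazole-promoted silylation of the primary alcohol is a standard protection and gives an ether that should survive hydride, Pd(0)/amine, hydrogenation and carbonate base.

**Step 4**
Reactants: 4 (R)-5-[2-(tert-butyldimethylsilyloxy)ethyl]-2,2,5-trimethyl-1,3-dioxolan-4-one
Product: 7 (R)-5-(tert-butyldimethylsilyloxy)-3-methylpent-1-yn-3-ol, via lactol 5 (not isolated), via hydroxy aldehyde 6 (not isolated)
Conditions: DIBAL-H, CH2Cl2, −78 °C; MeOH; then dimethyl (1-diazo-2-oxopropyl)phosphonate, K2CO3, MeOH, 0 → 25 °C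
Reagents that add atoms: dimethyl (1-diazo-2-oxopropyl)phosphonate, CC(=O)C(=[N+]=[N-])P(=O)(OC)OC
Why: One-pot half-reduction and Ohira–Bestmann (Seyferth–Gilbert) homologation, in which the lactol opens in methanolic carbonate with loss of acetone to an α-hydroxy aldehyde that has no α-hydrogen and so cannot epimerise before it is converted into the terminal alkyne.

**Step 5**
Reactants: 8 4-methoxy-2-methylaniline
Product: 9 2-iodo-4-methoxy-6-methylaniline
Conditions: I2, NaHCO3, CH2Cl2/H2O, 25 °C
Reagents that add atoms: iodine, II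
Why: Electrophilic aromatic iodination is directed by the amino group to its only free ortho position, the para position being blocked by OMe and the other ortho position by CH3.

**Step 6**
Reactants: 9 2-iodo-4-methoxy-6-methylaniline
Product: 11 2-bromo-1-iodo-5-methoxy-3-methylbenzene, via diazonium bromide 10 (not isolated)
Conditions: NaNO2, 48% HBr, H2O/MeCN, 0 °C; then CuBr, 0 → 60 °C
Reagents that add atoms: hydrobromic acid, Br; copper(I) bromide, [Cu]Br
Why: The Sandmeyer reaction replaces the diazotised amino group by bromine at the carbon flanked by CH3 and I, which is the future C8a.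

**Step 7**
Reactants: 11 2-bromo-1-iodo-5-methoxy-3-methylbenzene; 7 (R)-5-(tert-butyldimethylsilyloxy)-3-methylpent-1-yn-3-ol
Product: 12 (R)-1-(2-bromo-5-methoxy-3-methylphenyl)-5-(tert-butyldimethylsilyloxy)-3-methylpent-1-yn-3-ol
Conditions: Pd(PPh3)2Cl2 (2 mol %), CuI (4 mol %), Et3N, THF, 25 °C
Reagents that add atoms: none
Why: Sonogashira coupling should take place only at the C–I bond, whose oxidative addition at room temperature is far faster than that of the neighbouring C–Br bond, and the free tertiary propargylic alcohol is tolerated.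

**Step 8**
Reactants: 12 (R)-1-(2-bromo-5-methoxy-3-methylphenyl)-5-(tert-butyldimethylsilyloxy)-3-methylpent-1-yn-3-ol
Product: 13 (R,Z)-1-(2-bromo-5-methoxy-3-methylphenyl)-5-(tert-butyldimethylsilyloxy)-3-methylpent-1-en-3-ol
Conditions: H2 (1 atm), Lindlar catalyst, quinoline, EtOAc, 25 °C
Reagents that add atoms: none
Why: Lindlar semi-hydrogenation delivers both hydrogens to one face of the alkyne and stops at the Z alkene, and the poisoned catalyst should leave the aryl bromide intact.

**Step 9**
Reactants: 13 (R,Z)-1-(2-bromo-5-methoxy-3-methylphenyl)-5-(tert-butyldimethylsilyloxy)-3-methylpent-1-en-3-ol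
Product: 14 (R)-tert-butyl[2-(6-methoxy-2,8-dimethyl-2H-chromen-2-yl)ethoxy]dimethylsilane
Conditions: Pd(OAc)2 (3 mol %), 2-(di-tert-butylphosphino)-1,1'-binaphthyl (4 mol %), Cs2CO3, toluene, 80 °C
Reagents that add atoms: none
Why: Pd(0) should insert into the C8a–Br bond and, after carbonate removes the hydroxyl proton, the alkoxide should displace bromide on palladium to give a seven-membered aryl(alkoxo)palladium(II) chelate (Pd, C8a, C4a, C4, C3, C2, O1), from which C(sp2)–O reductive elimination forms O1–C8a. The closest known reaction type is the Buchwald–Hartwig-type intramolecular etherification of aryl bromides with tertiary alcohols promoted by bulky di-tert-butyl(biaryl)phosphines. The pyran ring closes by attack of O1 on the ipso carbon C8a, formally a 6-exo-trig closure realised as a reductive elimination, and the Z geometry of C3=C4 from step 8 is what brings O1 within reach of C8a. No stereocentre is formed and no bond to C2 is broken, so the R configuration from citramalic acid is carried over unchanged. Only chemoselectivity is needed (C–O reductive elimination against hydrodebromination, Heck-type insertion and alkene isomerisation): the alkoxide carbon bears no hydrogen, so neither a ketone nor a Pd–H can arise from it, insertion of the tethered alkene would need a four-membered palladacycle, and the hindered electron-rich ligand speeds up reductive elimination. The silyl ether, the aryl methyl ether and the cis alkene should be inert to Cs2CO3 in toluene.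

**Step 10**
Reactants: 14 (R)-tert-butyl[2-(6-methoxy-2,8-dimethyl-2H-chromen-2-yl)ethoxy]dimethylsilane
Product: 15 (R)-2-(6-methoxy-2,8-dimethyl-2H-chromen-2-yl)ethan-1-ol
Conditions: TBAF, THF, 0 → 25 °C
Reagents that add atoms: none
Why: Fluoride-induced desilylation is driven by the Si–F bond and touches neither the chromene alkene nor the aryl ethers.

**Step 11**
Reactants: 15 (R)-2-(6-methoxy-2,8-dimethyl-2H-chromen-2-yl)ethan-1-ol
Product: 16 (R)-2-(6-methoxy-2,8-dimethyl-2H-chromen-2-yl)acetaldehyde
Conditions: Dess–Martin periodinane, pyridine, CH2Cl2, 0 → 25 °C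
Reagents that add atoms: none
Why: Dess–Martin oxidation under buffered, non-basic conditions should give the β-aryloxy aldehyde without enolisation and β-elimination of the aryloxide, and the aldehyde is used directly.

**Step 12**
Reactants: 17 cis-1,5-dimethylbicyclo[3.3.0]octane-3,7-dione
Product: 18 cis-7,7-(2,2-dimethylpropane-1,3-diyldioxy)-1,5-dimethylbicyclo[3.3.0]octan-3-one
Conditions: 2,2-dimethylpropane-1,3-diol (1.0 equiv), TsOH (cat.), benzene, reflux (Dean–Stark)
Reagents that add atoms: 2,2-dimethylpropane-1,3-diol, OCC(C)(C)CO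
Why: Acid-catalysed ketalisation with one equivalent of diol masks one of the two equivalent ketones, and unchanged diketone and bis-ketal are separable and can be recycled.

**Step 13**
Reactants: 18 cis-7,7-(2,2-dimethylpropane-1,3-diyldioxy)-1,5-dimethylbicyclo[3.3.0]octan-3-one
Product: 21 cis-1,5-dimethylbicyclo[3.3.0]octan-3-one, via hydrazone 19 (not isolated), via ketal 20 (not isolated)
Conditions: N2H4·H2O, KOH, diethylene glycol, 130 → 200 °C; then 2 M HCl, THF, 25 °C
Reagents that add atoms: water, O
Why: Wolff–Kishner reduction (Huang-Minlon procedure) removes the free carbonyl while the base-stable ketal protects the other, and aqueous acid then releases the meso ketone whose unfunctionalised ring is the cyclopentane of the target.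

**Step 14**
Reactants: 21 cis-1,5-dimethylbicyclo[3.3.0]octan-3-one
Product: 22 trimethyl{[(1R,5S)-1,5-dimethylbicyclo[3.3.0]oct-2-en-3-yl]oxy}silane
Conditions: (R,R)-bis(1-phenylethyl)amine·HCl, n-BuLi (2 equiv), THF, −78 → 0 °C; then TMSCl, 21, −100 °C
Reagents that add atoms: chlorotrimethylsilane, C[Si](C)(C)Cl
Why: Enantiotopos-selective deprotonation of a meso cis-bicyclo[3.3.0]octan-3-one by a C2-symmetric chiral lithium amide with in situ silyl trapping is an established desymmetrisation, and by choosing which α-methylene becomes the enol carbon it fixes the absolute configuration of both quaternary carbons, which are already cis through the ring fusion.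

**Step 15**
Reactants: 22 trimethyl{[(1R,5S)-1,5-dimethylbicyclo[3.3.0]oct-2-en-3-yl]oxy}silane
Product: 23 2-[(1S,2S)-2-formyl-1,2-dimethylcyclopentyl]acetic acid
Conditions: O3, CH2Cl2/MeOH, −78 °C; then Me2S, −78 → 25 °C
Reagents that add atoms: ozone, [O-][O+]=O
Why: Ozonolysis of the silyl enol ether cleaves C2=C3 of the bicycle, leaving the aldehyde on one quaternary carbon and, after loss of the silyl group, the acetic acid arm on the other, with neither quaternary centre touched.

**Step 16**
Reactants: 23 2-[(1S,2S)-2-formyl-1,2-dimethylcyclopentyl]acetic acid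
Product: 25 2-[(1S,2S)-2-(dimethoxymethyl)-1,2-dimethylcyclopentyl]acetic acid, via methyl ester 24 (not isolated)
Conditions: HC(OMe)3, MeOH, TsOH (cat.), 40 °C; then LiOH, THF/H2O, 25 °C; AcOH to pH 5
Reagents that add atoms: trimethyl orthoformate, COC(OC)OC; methanol, CO
Why: Acid-catalysed acetalisation of the non-enolisable aldehyde (with Fischer esterification of the acid under the same conditions) followed by saponification, to which the acetal is inert, should give the acetal acid, which is used without storage.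

**Step 17**
Reactants: 25 2-[(1S,2S)-2-(dimethoxymethyl)-1,2-dimethylcyclopentyl]acetic acid
Product: 26 (1S,2R)-1-(dimethoxymethyl)-2-(iodomethyl)-1,2-dimethylcyclopentane
Conditions: PhI(OAc)2, I2, cyclohexane, hν (tungsten lamp), 60 °C
Reagents that add atoms: iodine, II
Why: Hunsdiecker-type iododecarboxylation with a hypervalent iodine(III) reagent goes through the acyl hypoiodite and a primary alkyl radical that is trapped by iodine, which gives the neopentyl iodide without any SN2 step at the hindered carbon and without skeletal rearrangement.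

**Step 18**
Reactants: 26 (1S,2R)-1-(dimethoxymethyl)-2-(iodomethyl)-1,2-dimethylcyclopentane; 16 (R)-2-(6-methoxy-2,8-dimethyl-2H-chromen-2-yl)acetaldehyde
Product: 30 (4aS,7aS)-3-{[(2R)-6-methoxy-2,8-dimethyl-2H-chromen-2-yl]methyl}-4a,7a-dimethyloctahydrocyclopenta[c]pyran-1-ol, via alkyllithium 27 (not isolated), via alkylcerium dichloride 28 (not isolated), via hydroxy acetal 29 (not isolated)
Conditions: 26, t-BuLi (2 equiv), Et2O/pentane, −78 °C; CeCl3, THF, −78 °C; 16, −78 °C; then 1 M HCl, THF, 0 → 25 °C
Reagents that add atoms: water, O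
Why: Iodine–lithium exchange gives a neopentyllithium without β-hydrogens, transmetalation to the weakly basic organocerium allows 1,2-addition to the enolisable β-aryloxy aldehyde instead of deprotonation, and aqueous acid then turns the δ-hydroxy dimethyl acetal into the six-membered lactol; the new carbinol centre is not controlled and is oxidised in step 21.

**Step 19**
Reactants: 30 (4aS,7aS)-3-{[(2R)-6-methoxy-2,8-dimethyl-2H-chromen-2-yl]methyl}-4a,7a-dimethyloctahydrocyclopenta[c]pyran-1-ol; 31 2-methylbut-3-yn-2-ol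
Product: 33 1-[(1S,2S)-2-{2-hydroxy-3-[(2R)-6-methoxy-2,8-dimethyl-2H-chromen-2-yl]propyl}-1,2-dimethylcyclopentyl]-4-methylpent-2-yne-1,4-diol, via bromomagnesium acetylide 32 (not isolated)
Conditions: 31, EtMgBr (2 equiv per alkyne), THF, 0 → 50 °C; then 30, THF, 50 °C; aq. NH4Cl
Reagents that add atoms: none
Why: The magnesium lactolate is in equilibrium with the open hydroxy aldehyde, to which an excess of the doubly metalated alkynol adds (alkynyl Grignard addition to a lactol) while the C2' oxygen stays as an alkoxide; the configuration of the new propargylic carbinol is irrelevant because it is oxidised in step 21.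

**Step 20**
Reactants: 33 1-[(1S,2S)-2-{2-hydroxy-3-[(2R)-6-methoxy-2,8-dimethyl-2H-chromen-2-yl]propyl}-1,2-dimethylcyclopentyl]-4-methylpent-2-yne-1,4-diol
Product: 34 (Z)-1-[(1S,2S)-2-{2-hydroxy-3-[(2R)-6-methoxy-2,8-dimethyl-2H-chromen-2-yl]propyl}-1,2-dimethylcyclopentyl]-4-methylpent-2-ene-1,4-diol
Conditions: H2 (1 atm), Lindlar catalyst, quinoline, EtOAc, 25 °C
Reagents that add atoms: none
Why: Lindlar semi-hydrogenation of the propargylic diol gives the Z alkene by syn delivery of hydrogen and should stop there, the disubstituted chromene alkene being much slower on the poisoned catalyst.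

**Step 21**
Reactants: 34 (Z)-1-[(1S,2S)-2-{2-hydroxy-3-[(2R)-6-methoxy-2,8-dimethyl-2H-chromen-2-yl]propyl}-1,2-dimethylcyclopentyl]-4-methylpent-2-ene-1,4-diol
Product: 35 (Z)-4-hydroxy-1-[(1S,2S)-2-{3-[(2R)-6-methoxy-2,8-dimethyl-2H-chromen-2-yl]-2-oxopropyl}-1,2-dimethylcyclopentyl]-4-methylpent-2-en-1-one
Conditions: Dess–Martin periodinane (excess), pyridine, CH2Cl2, 0 → 25 °C, dark
Reagents that add atoms: none
Why: Dess–Martin oxidation converts both secondary alcohols into ketones in one operation and leaves the tertiary alcohol alone, and the neutral buffered medium should avoid both retro-oxa-Michael opening at the new β-aryloxy ketone and Z to E isomerisation of the enone.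

**Compound list**

1 | (R)-citramalic acid | OC(=O)[C@@](C)(CC(=O)O)O | starting material
2 | (R)-2-(2,2,4-trimethyl-5-oxo-1,3-dioxolan-4-yl)acetic acid | CC1(C)OC(=O)[C@@](C)(CC(=O)O)O1 | intermediate
3 | (R)-5-(2-hydroxyethyl)-2,2,5-trimethyl-1,3-dioxolan-4-one | CC1(C)OC(=O)[C@@](C)(CCO)O1 | intermediate
4 | (R)-5-[2-(tert-butyldimethylsilyloxy)ethyl]-2,2,5-trimethyl-1,3-dioxolan-4-one | CC1(C)OC(=O)[C@@](C)(CCO[Si](C)(C)C(C)(C)C)O1 | intermediate
5 | (5R)-5-[2-(tert-butyldimethylsilyloxy)ethyl]-2,2,5-trimethyl-1,3-dioxolan-4-ol (lactol; both C4 epimers) | CC1(C)OC(O)[C@@](C)(CCO[Si](C)(C)C(C)(C)C)O1 | intermediate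
6 | (R)-4-(tert-butyldimethylsilyloxy)-2-hydroxy-2-methylbutanal | O=C[C@@](C)(CCO[Si](C)(C)C(C)(C)C)O | intermediate
7 | (R)-5-(tert-butyldimethylsilyloxy)-3-methylpent-1-yn-3-ol | C#C[C@](C)(O)CCO[Si](C)(C)C(C)(C)C | intermediate
8 | 4-methoxy-2-methylaniline | COc1ccc(N)c(C)c1 | starting material
9 | 2-iodo-4-methoxy-6-methylaniline | COc1cc(C)c(N)c(I)c1 | intermediate
10 | 2-iodo-4-methoxy-6-methylbenzenediazonium bromide | COc1cc(C)c([N+]#N)c(I)c1.[Br-] | intermediate
11 | 2-bromo-1-iodo-5-methoxy-3-methylbenzene | COc1cc(C)c(Br)c(I)c1 | intermediate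
12 | (R)-1-(2-bromo-5-methoxy-3-methylphenyl)-5-(tert-butyldimethylsilyloxy)-3-methylpent-1-yn-3-ol | COc1cc(C)c(Br)c(c1)C#C[C@](C)(O)CCO[Si](C)(C)C(C)(C)C | intermediate
13 | (R,Z)-1-(2-bromo-5-methoxy-3-methylphenyl)-5-(tert-butyldimethylsilyloxy)-3-methylpent-1-en-3-ol | COc1cc(C)c(Br)c(c1)/C=C\[C@](C)(O)CCO[Si](C)(C)C(C)(C)C | intermediate
14 | (R)-tert-butyl[2-(6-methoxy-2,8-dimethyl-2H-chromen-2-yl)ethoxy]dimethylsilane | COc1cc(C)c2c(c1)C=C[C@@](C)(CCO[Si](C)(C)C(C)(C)C)O2 | intermediate
15 | (R)-2-(6-methoxy-2,8-dimethyl-2H-chromen-2-yl)ethan-1-ol | COc1cc(C)c2c(c1)C=C[C@@](C)(CCO)O2 | intermediate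
16 | (R)-2-(6-methoxy-2,8-dimethyl-2H-chromen-2-yl)acetaldehyde | COc1cc(C)c2c(c1)C=C[C@@](C)(CC=O)O2 | intermediate
17 | cis-1,5-dimethylbicyclo[3.3.0]octane-3,7-dione | O=C1C[C@]2(C)CC(=O)C[C@]2(C)C1 | starting material
18 | cis-7,7-(2,2-dimethylpropane-1,3-diyldioxy)-1,5-dimethylbicyclo[3.3.0]octan-3-one | CC1(C)COC2(C[C@]3(C)CC(=O)C[C@]3(C)C2)OC1 | intermediate
19 | hydrazone of 18 | CC1(C)COC2(C[C@]3(C)CC(=NN)C[C@]3(C)C2)OC1 | intermediate
20 | cis-3,3-(2,2-dimethylpropane-1,3-diyldioxy)-1,5-dimethylbicyclo[3.3.0]octane | CC1(C)COC2(C[C@]3(C)CCC[C@]3(C)C2)OC1 | intermediate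
21 | cis-1,5-dimethylbicyclo[3.3.0]octan-3-one (meso) | O=C1C[C@]2(C)CCC[C@]2(C)C1 | intermediate
22 | trimethyl{[(1R,5S)-1,5-dimethylbicyclo[3.3.0]oct-2-en-3-yl]oxy}silane | C1[C@]2(C)CCC[C@]2(C)C=C1O[Si](C)(C)C | intermediate
23 | 2-[(1S,2S)-2-formyl-1,2-dimethylcyclopentyl]acetic acid | OC(=O)C[C@]1(C)CCC[C@]1(C)C=O | intermediate
24 | methyl 2-[(1S,2S)-2-(dimethoxymethyl)-1,2-dimethylcyclopentyl]acetate | COC(=O)C[C@]1(C)CCC[C@]1(C)C(OC)OC | intermediate
25 | 2-[(1S,2S)-2-(dimethoxymethyl)-1,2-dimethylcyclopentyl]acetic acid | OC(=O)C[C@]1(C)CCC[C@]1(C)C(OC)OC | intermediate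
26 | (1S,2R)-1-(dimethoxymethyl)-2-(iodomethyl)-1,2-dimethylcyclopentane | IC[C@]1(C)CCC[C@]1(C)C(OC)OC | intermediate
27 | [(1R,2S)-2-(dimethoxymethyl)-1,2-dimethylcyclopentyl]methyllithium | [Li]C[C@]1(C)CCC[C@]1(C)C(OC)OC | intermediate
28 | dichloro{[(1R,2S)-2-(dimethoxymethyl)-1,2-dimethylcyclopentyl]methyl}cerium | Cl[Ce](Cl)C[C@]1(C)CCC[C@]1(C)C(OC)OC | intermediate
29 | 1-[(1S,2S)-2-(dimethoxymethyl)-1,2-dimethylcyclopentyl]-3-[(2R)-6-methoxy-2,8-dimethyl-2H-chromen-2-yl]propan-2-ol (both C2 epimers) | COc1cc(C)c2c(c1)C=C[C@@](C)(CC(O)C[C@]1(C)CCC[C@]1(C)C(OC)OC)O2 | intermediate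
30 | (4aS,7aS)-3-{[(2R)-6-methoxy-2,8-dimethyl-2H-chromen-2-yl]methyl}-4a,7a-dimethyloctahydrocyclopenta[c]pyran-1-ol (epimers at C1 and C3) | COc1cc(C)c2c(c1)C=C[C@@](C)(CC1C[C@]3(C)CCC[C@]3(C)C(O)O1)O2 | intermediate
31 | 2-methylbut-3-yn-2-ol | CC(C)(O)C#C | starting material
32 | bromomagnesium 4-(bromomagnesio)-2-methylbut-3-yn-2-olate | CC(C)(O[Mg]Br)C#C[Mg]Br | intermediate
33 | 1-[(1S,2S)-2-{2-hydroxy-3-[(2R)-6-methoxy-2,8-dimethyl-2H-chromen-2-yl]propyl}-1,2-dimethylcyclopentyl]-4-methylpent-2-yne-1,4-diol (epimers at both secondary carbinols) | COc1cc(C)c2c(c1)C=C[C@@](C)(CC(O)C[C@]1(C)CCC[C@]1(C)C(O)C#CC(C)(C)O)O2 | intermediate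
34 | (Z)-1-[(1S,2S)-2-{2-hydroxy-3-[(2R)-6-methoxy-2,8-dimethyl-2H-chromen-2-yl]propyl}-1,2-dimethylcyclopentyl]-4-methylpent-2-ene-1,4-diol (epimers at both secondary carbinols) | COc1cc(C)c2c(c1)C=C[C@@](C)(CC(O)C[C@]1(C)CCC[C@]1(C)C(O)/C=C\C(C)(C)O)O2 | intermediate
35 | (Z)-4-hydroxy-1-[(1S,2S)-2-{3-[(2R)-6-methoxy-2,8-dimethyl-2H-chromen-2-yl]-2-oxopropyl}-1,2-dimethylcyclopentyl]-4-methylpent-2-en-1-one | COc1cc(C)c2c(c1)C=C[C@@](C)(CC(=O)C[C@]1(C)CCC[C@]1(C)C(=O)/C=C\C(C)(C)O)O2 | target

**Step count and risks**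

Total: 21 steps. Longest linear sequence: 13 steps (1–4, 7–11, 18–21) from (R)-citramalic acid; the cyclopentane branch (12–17) joins at step 18.

Step 18 is the most exposed. The iodine–lithium exchange may be incomplete or the neopentyl organometallic may be protonated before it adds. Any residual basicity could also enolise aldehyde 16 and expel the aryloxide, opening the pyran ring. The fallback makes the same C2'–C3' bond by a radical route without any carbanion and sets out from acid 25 and aldehyde 16. Acid 25 is esterified with N-hydroxyphthalimide (DIC, DMAP cat.) to 1,3-dioxoisoindolin-2-yl 2-[(1S,2S)-2-(dimethoxymethyl)-1,2-dimethylcyclopentyl]acetate F1. Aldehyde 16 is oxidised (Pinnick conditions) to (R)-2-(6-methoxy-2,8-dimethyl-2H-chromen-2-yl)acetic acid F2, which is converted with 2,2'-dipyridyl disulfide and PPh3 into its S-(pyridin-2-yl) thioester F3. Nickel-catalysed reductive cross-electrophile coupling of the two activated esters (NiBr2·dme, 4,4'-di-tert-butyl-2,2'-bipyridine, Zn, DMA/THF) should give, by decarboxylative acylation, 1-[(1S,2S)-2-(dimethoxymethyl)-1,2-dimethylcyclopentyl]-3-[(2R)-6-methoxy-2,8-dimethyl-2H-chromen-2-yl]propan-2-one F4. Reduction with NaBH4 at 0 °C returns to the route at 29, which is hydrolysed to 30 as in step 18.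

Step 14 may discriminate poorly between the two enantiotopic α-methylene groups, and the labile enol silane may partly revert to the meso ketone, so that the cyclopentane fragment is not enantiomerically pure. The fallback replaces asymmetric deprotonation by a classical resolution and sets out from 21. LDA and TMSCl give the racemic trimethylsilyl enol ether F5, and ozonolysis as in step 15 gives racemic 2-(2-formyl-1,2-dimethylcyclopentyl)acetic acid F6. The conditions of step 16 then lead through the racemic methyl ester acetal F7 to racemic 2-[2-(dimethoxymethyl)-1,2-dimethylcyclopentyl]acetic acid F8. Crystallisation with 1-phenylethylamine (whichever enantiomer gives the less soluble salt of the wanted acid) should give the 1-phenylethylammonium salt of the (1S,2S) acid F9, and mild acidification returns to the route at 25. The same salt formation can also be used to raise the enantiomeric purity of 25 made by step 14.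

Step 19 depends on the hindered lactol opening to its hydroxy aldehyde. If that equilibrium is too unfavourable or too slow, the alkynyl reagent only deprotonates the lactol and no carbon–carbon bond forms. The fallback raises the oxidation level and sets out from 30. Oxidation with TEMPO and PhI(OAc)2 gives the δ-lactone (4aS,7aS)-3-{[(2R)-6-methoxy-2,8-dimethyl-2H-chromen-2-yl]methyl}-4a,7a-dimethylhexahydrocyclopenta[c]pyran-1(3H)-one F10. A single addition of reagent 32 to the lactone carbonyl (the hemiketal alkoxide resists a second addition) gives after work-up the hydroxy ynone 4-hydroxy-1-[(1S,2S)-2-{2-hydroxy-3-[(2R)-6-methoxy-2,8-dimethyl-2H-chromen-2-yl]propyl}-1,2-dimethylcyclopentyl]-4-methylpent-2-yn-1-one F11, in equilibrium with its cyclic hemiketal. Lindlar semi-hydrogenation gives the corresponding (Z)-enone alcohol F12, and Dess–Martin oxidation of the one remaining secondary alcohol arrives directly at 35.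

**Further compounds**

F1 | step 18 | 1,3-dioxoisoindolin-2-yl 2-[(1S,2S)-2-(dimethoxymethyl)-1,2-dimethylcyclopentyl]acetate | O=C(C[C@]1(C)CCC[C@]1(C)C(OC)OC)ON1C(=O)c2ccccc2C1=O
F2 | step 18 | (R)-2-(6-methoxy-2,8-dimethyl-2H-chromen-2-yl)acetic acid | COc1cc(C)c2c(c1)C=C[C@@](C)(CC(=O)O)O2
F3 | step 18 | S-(pyridin-2-yl) (R)-2-(6-methoxy-2,8-dimethyl-2H-chromen-2-yl)ethanethioate | COc1cc(C)c2c(c1)C=C[C@@](C)(CC(=O)Sc1ccccn1)O2
F4 | step 18 | 1-[(1S,2S)-2-(dimethoxymethyl)-1,2-dimethylcyclopentyl]-3-[(2R)-6-methoxy-2,8-dimethyl-2H-chromen-2-yl]propan-2-one | COc1cc(C)c2c(c1)C=C[C@@](C)(CC(=O)C[C@]1(C)CCC[C@]1(C)C(OC)OC)O2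
F5 | step 14 | racemic trimethyl[(cis-1,5-dimethylbicyclo[3.3.0]oct-2-en-3-yl)oxy]silane | C1[C@]2(C)CCC[C@]2(C)C=C1O[Si](C)(C)C.C1[C@@]2(C)CCC[C@@]2(C)C=C1O[Si](C)(C)C
F6 | step 14 | racemic 2-(2-formyl-1,2-dimethylcyclopentyl)acetic acid (cis methyls) | OC(=O)C[C@]1(C)CCC[C@]1(C)C=O.OC(=O)C[C@@]1(C)CCC[C@@]1(C)C=O
F7 | step 14 | racemic methyl 2-[2-(dimethoxymethyl)-1,2-dimethylcyclopentyl]acetate (cis methyls) | COC(=O)C[C@]1(C)CCC[C@]1(C)C(OC)OC.COC(=O)C[C@@]1(C)CCC[C@@]1(C)C(OC)OC
F8 | step 14 | racemic 2-[2-(dimethoxymethyl)-1,2-dimethylcyclopentyl]acetic acid (cis methyls) | OC(=O)C[C@]1(C)CCC[C@]1(C)C(OC)OC.OC(=O)C[C@@]1(C)CCC[C@@]1(C)C(OC)OC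
F9 | step 14 | 1-phenylethylammonium 2-[(1S,2S)-2-(dimethoxymethyl)-1,2-dimethylcyclopentyl]acetate (one amine enantiomer, its stereocentre left unspecified in the SMILES) | [O-]C(=O)C[C@]1(C)CCC[C@]1(C)C(OC)OC.CC([NH3+])c1ccccc1
F10 | step 19 | (4aS,7aS)-3-{[(2R)-6-methoxy-2,8-dimethyl-2H-chromen-2-yl]methyl}-4a,7a-dimethylhexahydrocyclopenta[c]pyran-1(3H)-one | COc1cc(C)c2c(c1)C=C[C@@](C)(CC1C[C@]3(C)CCC[C@]3(C)C(=O)O1)O2
F11 | step 19 | 4-hydroxy-1-[(1S,2S)-2-{2-hydroxy-3-[(2R)-6-methoxy-2,8-dimethyl-2H-chromen-2-yl]propyl}-1,2-dimethylcyclopentyl]-4-methylpent-2-yn-1-one | COc1cc(C)c2c(c1)C=C[C@@](C)(CC(O)C[C@]1(C)CCC[C@]1(C)C(=O)C#CC(C)(C)O)O2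
F12 | step 19 | (Z)-4-hydroxy-1-[(1S,2S)-2-{2-hydroxy-3-[(2R)-6-methoxy-2,8-dimethyl-2H-chromen-2-yl]propyl}-1,2-dimethylcyclopentyl]-4-methylpent-2-en-1-one | COc1cc(C)c2c(c1)C=C[C@@](C)(CC(O)C[C@]1(C)CCC[C@]1(C)C(=O)/C=C\C(C)(C)O)O2
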